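**Plan**

1. Labels: ring A is the 3,4,5-trimethoxyphenyl on the acetoxy carbon C7; C8 is the methyl-bearing carbon joined through oxygen to ring B (the central 3,5-dimethoxy-4-oxyphenyl); C7' is the benzylic CH2 on ring B, C8' the lower ether carbon, C9' its methyl; ring C is the 2,6-dimethoxy-4-propenylphenyl.
2. Enabling feature: C8' carries the ring C aryloxy oxygen, C9' and the C7'H2–ring B benzyl group, so without C9' it is the carbonyl carbon of the ring C aryl ester of ring B acetic acid. A titanium methylidene adds C9' as the C8'=C9' enol ether.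
3. Retrosynthetic cuts, in order: C7–OAc; ring C–propenyl; the two C–H bonds across C8'=C9'; C8'=C9'; the ring C O–C8' acyl bond; ring B–CH2CO2H back to an allyl group; C7–ring A; C8–O(ring B).
4. Forward, the open chain is joined linearly from ring B: lactate ether, Weinreb amide, ring A ketone, erythro alcohol, silyl ether, allyl cleavage to the arylacetic acid, ring C aryl ester, methylenation, hydrogenation, propenylation, desilylation, acetylation. No ring is formed.
5. Stereochemistry: C8 (R) from ethyl (S)-lactate by Mitsunobu inversion; C7 (S) by chelation-controlled ketone reduction; C8' (R) by catalyst-controlled hydrogenation of the enol ether; the E-propenyl geometry from the E-boronate.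

Key step: step 9

Abbreviations: TBS = tert-butyldimethylsilyl; NMO = N-methylmorpholine N-oxide; DIAD = diisopropyl azodicarboxylate; cod = 1,5-cyclooctadiene; BArF = B[3,5-(CF3)2C6H3]4.

Remark (assumption): the sense of induction of the iridium catalyst in step 10 cannot be derived from precedent for this substrate, so the ligand enantiomer that gives 8'R is taken to be found by screening and confirmed by correlation with material from the Mitsunobu fallback.

**Route**

Step 1
Reactants: 1 4-allyl-2,6-dimethoxyphenol; 2 ethyl (S)-lactate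
Product: 3 ethyl (2R)-2-(4-allyl-2,6-dimethoxyphenoxy)propanoate
Conditions: PPh3, DIAD, THF, 0 °C → rt
Reagents that add atoms: none
Why: Mitsunobu etherification of the acidic, hindered phenol with an α-hydroxy ester is an SN2 displacement at the activated lactate carbon, so the (S)-carbinol should be inverted cleanly to the (R)-aryl ether that becomes C8.

Step 2
Reactants: 3 ethyl (2R)-2-(4-allyl-2,6-dimethoxyphenoxy)propanoate
Product: 4 (2R)-2-(4-allyl-2,6-dimethoxyphenoxy)-N-methoxy-N-methylpropanamide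
Conditions: MeNH(OMe)·HCl (1.5 equiv), iPrMgCl (3.0 equiv), THF, −20 °C
Reagents that add atoms: N,O-dimethylhydroxylamine hydrochloride, CNOC.Cl
Why: Weinreb amide formation by ester aminolysis with the chloromagnesium amide made in situ should proceed at low temperature without epimerising the α-aryloxy centre or touching the allyl group.

Step 3
Reactants: 4 (2R)-2-(4-allyl-2,6-dimethoxyphenoxy)-N-methoxy-N-methylpropanamide; 5 5-bromo-1,2,3-trimethoxybenzene
Product: 7 (2R)-2-(4-allyl-2,6-dimethoxyphenoxy)-1-(3,4,5-trimethoxyphenyl)propan-1-one, via 3,4,5-trimethoxyphenylmagnesium bromide 6 (not isolated)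
Conditions: 5, Mg, THF, rt → reflux; then 4, THF, 0 °C; cold 1 M HCl quench
Reagents that add atoms: none
Why: In this Weinreb ketone synthesis the Grignard adduct is held as a magnesium chelate until the acidic quench, which should prevent over-addition and keep the epimerisable α-aryloxy ketone away from base.

Step 4
Reactants: 7 (2R)-2-(4-allyl-2,6-dimethoxyphenoxy)-1-(3,4,5-trimethoxyphenyl)propan-1-one
Product: 8 (1S,2R)-2-(4-allyl-2,6-dimethoxyphenoxy)-1-(3,4,5-trimethoxyphenyl)propan-1-ol (erythro)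
Conditions: Zn(BH4)2, Et2O, −30 → 0 °C; aq NH4Cl
Reagents that add atoms: none
Why: In this chelation-controlled (Cram cyclic model) reduction zinc should bridge the carbonyl oxygen and the C8 aryloxy/ortho-methoxy oxygens, so hydride enters from the C8–H side and sets C7 as S (erythro).

Step 5
Reactants: 8 (1S,2R)-2-(4-allyl-2,6-dimethoxyphenoxy)-1-(3,4,5-trimethoxyphenyl)propan-1-ol
Product: 9 tert-butyl{[(1S,2R)-2-(4-allyl-2,6-dimethoxyphenoxy)-1-(3,4,5-trimethoxyphenyl)propyl]oxy}dimethylsilane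
Conditions: TBSOTf, 2,6-lutidine, CH2Cl2, 0 °C
Reagents that add atoms: tert-butyldimethylsilyl trifluoromethanesulfonate, CC(C)(C)[Si](C)(C)OS(=O)(=O)C(F)(F)F
Why: Silyl triflate silylation of the hindered benzylic alcohol gives a group that is inert to the titanium methylidene (unlike the final acetate) and is later removed by fluoride without ionising C7.

Step 6
Reactants: 9 tert-butyl{[(1S,2R)-2-(4-allyl-2,6-dimethoxyphenoxy)-1-(3,4,5-trimethoxyphenyl)propyl]oxy}dimethylsilane
Product: 11 (3,5-dimethoxy-4-{[(1S,2R)-1-(tert-butyldimethylsilyloxy)-1-(3,4,5-trimethoxyphenyl)propan-2-yl]oxy}phenyl)acetaldehyde, via vicinal diol 10 (not isolated)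
Conditions: OsO4 (2 mol %), NMO, acetone/H2O, rt; then NaIO4, rt; used crude
Reagents that add atoms: N-methylmorpholine N-oxide, C[N+]1([O-])CCOCC1; water, O (oxygen delivered through OsO4)
Why: Upjohn dihydroxylation of the only alkene followed by periodate glycol cleavage (Lemieux–Johnson type) should shorten the allyl group to the arylacetaldehyde without oxidising the electron-rich rings.

Step 7
Reactants: 11 (3,5-dimethoxy-4-{[(1S,2R)-1-(tert-butyldimethylsilyloxy)-1-(3,4,5-trimethoxyphenyl)propan-2-yl]oxy}phenyl)acetaldehyde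
Product: 12 (3,5-dimethoxy-4-{[(1S,2R)-1-(tert-butyldimethylsilyloxy)-1-(3,4,5-trimethoxyphenyl)propan-2-yl]oxy}phenyl)acetic acid
Conditions: NaClO2, NaH2PO4, 2-methyl-2-butene, t-BuOH/H2O, 0 °C → rt
Reagents that add atoms: sodium chlorite, [Na+].[O-]Cl=O
Why: Pinnick oxidation converts the aldehyde to the acid under buffered conditions, the alkene scavenger trapping HOCl before it can chlorinate rings A and B.

Step 8
Reactants: 12 (3,5-dimethoxy-4-{[(1S,2R)-1-(tert-butyldimethylsilyloxy)-1-(3,4,5-trimethoxyphenyl)propan-2-yl]oxy}phenyl)acetic acid; 13 4-bromo-2,6-dimethoxyphenol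
Product: 14 4-bromo-2,6-dimethoxyphenyl (3,5-dimethoxy-4-{[(1S,2R)-1-(tert-butyldimethylsilyloxy)-1-(3,4,5-trimethoxyphenyl)propan-2-yl]oxy}phenyl)acetate
Conditions: DCC, DMAP (cat.), CH2Cl2, 0 °C → rt
Reagents that add atoms: none
Why: Steglich esterification forms the hindered ring C–O–C8' bond as a simple acylation of the phenol, and the bromide holds the place of the propenyl group, which would not survive step 10.

Step 9
Reactants: 14 4-bromo-2,6-dimethoxyphenyl (3,5-dimethoxy-4-{[(1S,2R)-1-(tert-butyldimethylsilyloxy)-1-(3,4,5-trimethoxyphenyl)propan-2-yl]oxy}phenyl)acetate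
Product: 15 5-bromo-2-{[3-(3,5-dimethoxy-4-{[(1S,2R)-1-(tert-butyldimethylsilyloxy)-1-(3,4,5-trimethoxyphenyl)propan-2-yl]oxy}phenyl)prop-1-en-2-yl]oxy}-1,3-dimethoxybenzene
Conditions: Cp2Ti(μ-Cl)(μ-CH2)AlMe2 (Tebbe reagent, 1.5 equiv, toluene), pyridine (cat.), THF, −40 → 0 °C; aq NaOH quench; basic Al2O3 chromatography
Reagents that add atoms: Cp2Ti(μ-Cl)(μ-CH2)AlMe2, C[Al-]1(C)C[Ti](C2C=CC=C2)(C2C=CC=C2)[Cl+]1
Why: Pyridine and THF free the titanocene methylidene Cp2Ti=CH2 from the aluminium-bridged reagent; it adds across the ester C=O in a [2+2] fashion to an oxatitanacyclobutane, which cycloreverts to the C8'=C9' enol ether and titanocene oxide, driven by the strong Ti=O bond. The closest known reaction type is the Tebbe methylenation of esters, aryl esters such as phenyl benzoate included, to aryl 1-substituted vinyl ethers. No ring is closed and no stereocentre is created; C7 and C8 are remote and untouched. The step needs chemoselectivity and positional integrity: the ester is the only carbonyl in 14 (silyl ether, aryl bromide and methyl ethers are inert), the weakly basic, oxophilic methylidene should olefinate faster than it deprotonates the C7' methylene at low temperature, and the basic quench with chromatography on a basic support should keep the terminal double bond from hydrolysing or moving into conjugation with ring B.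

Step 10
Reactants: 15 5-bromo-2-{[3-(3,5-dimethoxy-4-{[(1S,2R)-1-(tert-butyldimethylsilyloxy)-1-(3,4,5-trimethoxyphenyl)propan-2-yl]oxy}phenyl)prop-1-en-2-yl]oxy}-1,3-dimethoxybenzene
Product: 16 5-bromo-2-{[(2R)-1-(3,5-dimethoxy-4-{[(1S,2R)-1-(tert-butyldimethylsilyloxy)-1-(3,4,5-trimethoxyphenyl)propan-2-yl]oxy}phenyl)propan-2-yl]oxy}-1,3-dimethoxybenzene
Conditions: [Ir(cod)(L)]BArF (2 mol %; L = one enantiomer of 4-tert-butyl-2-[2-(diphenylphosphino)phenyl]-4,5-dihydrooxazole), H2 (1 bar), CH2Cl2, 0 °C → rt; C8' epimers separated by preparative HPLC if needed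
Reagents that add atoms: none
Why: Proposed new method: the cationic iridium P,N dihydride should bind the 1,1-disubstituted C8'=C9' bond and deliver H2 by migratory insertion and reductive elimination to the face fixed by the ligand, the bulky 2,6-dimethoxyaryloxy group and the benzyl group occupying different quadrants, so that C8' (R) is catalyst-controlled while the remote C7/C8 centres exert no bias and the aryl bromide and silyl ether are tolerated; the closest known reaction type is the iridium phosphine–oxazoline (Pfaltz-type) asymmetric hydrogenation of enol ethers and of unfunctionalised 1,1-disubstituted alkenes, which has not been shown for aryl 1-benzylvinyl ethers, and low pressure and temperature are chosen to outrun double-bond migration.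

Step 11
Reactants: 16 5-bromo-2-{[(2R)-1-(3,5-dimethoxy-4-{[(1S,2R)-1-(tert-butyldimethylsilyloxy)-1-(3,4,5-trimethoxyphenyl)propan-2-yl]oxy}phenyl)propan-2-yl]oxy}-1,3-dimethoxybenzene; 17 (E)-4,4,5,5-tetramethyl-2-(prop-1-en-1-yl)-1,3,2-dioxaborolane
Product: 18 2-{[(2R)-1-(3,5-dimethoxy-4-{[(1S,2R)-1-(tert-butyldimethylsilyloxy)-1-(3,4,5-trimethoxyphenyl)propan-2-yl]oxy}phenyl)propan-2-yl]oxy}-1,3-dimethoxy-5-[(E)-prop-1-en-1-yl]benzene
Conditions: Pd(OAc)2 (5 mol %), SPhos, K3PO4, toluene/H2O, 80 °C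
Reagents that add atoms: none
Why: Suzuki–Miyaura coupling of the unhindered, electron-rich aryl bromide (oxidative addition to zerovalent palladium aided by the biaryl phosphine) with the E-alkenylboronate proceeds with retention of alkene geometry.

Step 12
Reactants: 18 2-{[(2R)-1-(3,5-dimethoxy-4-{[(1S,2R)-1-(tert-butyldimethylsilyloxy)-1-(3,4,5-trimethoxyphenyl)propan-2-yl]oxy}phenyl)propan-2-yl]oxy}-1,3-dimethoxy-5-[(E)-prop-1-en-1-yl]benzene
Product: 19 (1S,2R)-2-{4-[(2R)-2-{2,6-dimethoxy-4-[(E)-prop-1-en-1-yl]phenoxy}propyl]-2,6-dimethoxyphenoxy}-1-(3,4,5-trimethoxyphenyl)propan-1-ol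
Conditions: Bu4NF, THF, 0 °C → rt
Reagents that add atoms: none
Why: Fluoride desilylation frees the C7 alcohol under non-acidic conditions, so neither the benzylic C7–O bond nor the propenyl group should be affected.

Step 13
Reactants: 19 (1S,2R)-2-{4-[(2R)-2-{2,6-dimethoxy-4-[(E)-prop-1-en-1-yl]phenoxy}propyl]-2,6-dimethoxyphenoxy}-1-(3,4,5-trimethoxyphenyl)propan-1-ol
Product: 20 (1S,2R)-2-{4-[(2R)-2-{2,6-dimethoxy-4-[(E)-prop-1-en-1-yl]phenoxy}propyl]-2,6-dimethoxyphenoxy}-1-(3,4,5-trimethoxyphenyl)propyl acetate (CNP0157869.1)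
Conditions: Ac2O, pyridine, DMAP (cat.), CH2Cl2, rt
Reagents that add atoms: acetic anhydride, CC(=O)OC(C)=O
Why: DMAP-catalysed O-acylation of the secondary benzylic alcohol retains configuration at C7 and completes the target.

**Compound list**

1 | 4-allyl-2,6-dimethoxyphenol | C=CCc1cc(OC)c(O)c(OC)c1 | starting material
2 | ethyl (S)-lactate | CCOC(=O)[C@H](C)O | starting material
3 | ethyl (2R)-2-(4-allyl-2,6-dimethoxyphenoxy)propanoate | C=CCc1cc(OC)c(O[C@H](C)C(=O)OCC)c(OC)c1 | intermediate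
4 | (2R)-2-(4-allyl-2,6-dimethoxyphenoxy)-N-methoxy-N-methylpropanamide | C=CCc1cc(OC)c(O[C@H](C)C(=O)N(C)OC)c(OC)c1 | intermediate
5 | 5-bromo-1,2,3-trimethoxybenzene | COc1cc(Br)cc(OC)c1OC | starting material
6 | 3,4,5-trimethoxyphenylmagnesium bromide | COc1cc([Mg]Br)cc(OC)c1OC | intermediate (not isolated)
7 | (2R)-2-(4-allyl-2,6-dimethoxyphenoxy)-1-(3,4,5-trimethoxyphenyl)propan-1-one | C=CCc1cc(OC)c(O[C@H](C)C(=O)c2cc(OC)c(OC)c(OC)c2)c(OC)c1 | intermediate
8 | (1S,2R)-2-(4-allyl-2,6-dimethoxyphenoxy)-1-(3,4,5-trimethoxyphenyl)propan-1-ol | C=CCc1cc(OC)c(O[C@H](C)[C@@H](O)c2cc(OC)c(OC)c(OC)c2)c(OC)c1 | intermediate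
9 | tert-butyl{[(1S,2R)-2-(4-allyl-2,6-dimethoxyphenoxy)-1-(3,4,5-trimethoxyphenyl)propyl]oxy}dimethylsilane | C=CCc1cc(OC)c(O[C@H](C)[C@@H](O[Si](C)(C)C(C)(C)C)c2cc(OC)c(OC)c(OC)c2)c(OC)c1 | intermediate
10 | 3-(3,5-dimethoxy-4-{[(1S,2R)-1-(tert-butyldimethylsilyloxy)-1-(3,4,5-trimethoxyphenyl)propan-2-yl]oxy}phenyl)propane-1,2-diol (both C2 epimers) | OCC(O)Cc1cc(OC)c(O[C@H](C)[C@@H](O[Si](C)(C)C(C)(C)C)c2cc(OC)c(OC)c(OC)c2)c(OC)c1 | intermediate (not isolated)
11 | (3,5-dimethoxy-4-{[(1S,2R)-1-(tert-butyldimethylsilyloxy)-1-(3,4,5-trimethoxyphenyl)propan-2-yl]oxy}phenyl)acetaldehyde | O=CCc1cc(OC)c(O[C@H](C)[C@@H](O[Si](C)(C)C(C)(C)C)c2cc(OC)c(OC)c(OC)c2)c(OC)c1 | intermediate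
12 | (3,5-dimethoxy-4-{[(1S,2R)-1-(tert-butyldimethylsilyloxy)-1-(3,4,5-trimethoxyphenyl)propan-2-yl]oxy}phenyl)acetic acid | OC(=O)Cc1cc(OC)c(O[C@H](C)[C@@H](O[Si](C)(C)C(C)(C)C)c2cc(OC)c(OC)c(OC)c2)c(OC)c1 | intermediate
13 | 4-bromo-2,6-dimethoxyphenol | Oc1c(OC)cc(Br)cc1OC | starting material
14 | 4-bromo-2,6-dimethoxyphenyl (3,5-dimethoxy-4-{[(1S,2R)-1-(tert-butyldimethylsilyloxy)-1-(3,4,5-trimethoxyphenyl)propan-2-yl]oxy}phenyl)acetate | Brc1cc(OC)c(OC(=O)Cc2cc(OC)c(O[C@H](C)[C@@H](O[Si](C)(C)C(C)(C)C)c3cc(OC)c(OC)c(OC)c3)c(OC)c2)c(OC)c1 | intermediate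
15 | 5-bromo-2-{[3-(3,5-dimethoxy-4-{[(1S,2R)-1-(tert-butyldimethylsilyloxy)-1-(3,4,5-trimethoxyphenyl)propan-2-yl]oxy}phenyl)prop-1-en-2-yl]oxy}-1,3-dimethoxybenzene | Brc1cc(OC)c(OC(=C)Cc2cc(OC)c(O[C@H](C)[C@@H](O[Si](C)(C)C(C)(C)C)c3cc(OC)c(OC)c(OC)c3)c(OC)c2)c(OC)c1 | intermediate
16 | 5-bromo-2-{[(2R)-1-(3,5-dimethoxy-4-{[(1S,2R)-1-(tert-butyldimethylsilyloxy)-1-(3,4,5-trimethoxyphenyl)propan-2-yl]oxy}phenyl)propan-2-yl]oxy}-1,3-dimethoxybenzene | Brc1cc(OC)c(O[C@H](C)Cc2cc(OC)c(O[C@H](C)[C@@H](O[Si](C)(C)C(C)(C)C)c3cc(OC)c(OC)c(OC)c3)c(OC)c2)c(OC)c1 | intermediate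
17 | (E)-4,4,5,5-tetramethyl-2-(prop-1-en-1-yl)-1,3,2-dioxaborolane | C/C=C/B1OC(C)(C)C(C)(C)O1 | starting material
18 | 2-{[(2R)-1-(3,5-dimethoxy-4-{[(1S,2R)-1-(tert-butyldimethylsilyloxy)-1-(3,4,5-trimethoxyphenyl)propan-2-yl]oxy}phenyl)propan-2-yl]oxy}-1,3-dimethoxy-5-[(E)-prop-1-en-1-yl]benzene | C/C=C/c1cc(OC)c(O[C@H](C)Cc2cc(OC)c(O[C@H](C)[C@@H](O[Si](C)(C)C(C)(C)C)c3cc(OC)c(OC)c(OC)c3)c(OC)c2)c(OC)c1 | intermediate
19 | (1S,2R)-2-{4-[(2R)-2-{2,6-dimethoxy-4-[(E)-prop-1-en-1-yl]phenoxy}propyl]-2,6-dimethoxyphenoxy}-1-(3,4,5-trimethoxyphenyl)propan-1-ol | C/C=C/c1cc(OC)c(O[C@H](C)Cc2cc(OC)c(O[C@H](C)[C@@H](O)c3cc(OC)c(OC)c(OC)c3)c(OC)c2)c(OC)c1 | intermediate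
20 | (1S,2R)-2-{4-[(2R)-2-{2,6-dimethoxy-4-[(E)-prop-1-en-1-yl]phenoxy}propyl]-2,6-dimethoxyphenoxy}-1-(3,4,5-trimethoxyphenyl)propyl acetate | C/C=C/c1cc(OC)c(O[C@H](C)Cc2cc(OC)c(O[C@H](C)[C@@H](OC(C)=O)c3cc(OC)c(OC)c(OC)c3)c(OC)c2)c(OC)c1 | target

**Step count**

Total steps: 13. Longest linear sequence: 13 steps (from 1 and 2 to 20); the arylmagnesium reagent 6 is made within step 3.

**Steps most likely to fail**

Step 10 (asymmetric hydrogenation). The catalyst may discriminate poorly between the two faces of an enol ether whose C8' substituents are of similar size, and the acidic iridium hydride may move the double bond toward ring B or cleave the enol ether, so that alkene isomers are reduced with different selectivity. The fallback uses known chemistry and forms the C8'–O bond by SN2 inversion. It sets out from 9. Epoxidation of the allyl group (mCPBA, NaHCO3, CH2Cl2) should give tert-butyl{[(1S,2R)-2-{2,6-dimethoxy-4-[(oxiran-2-yl)methyl]phenoxy}-1-(3,4,5-trimethoxyphenyl)propyl]oxy}dimethylsilane as both oxirane epimers F1. Hydrolytic kinetic resolution with Co(salen)(OAc) (trivalent cobalt; salen = N,N'-bis(3,5-di-tert-butylsalicylidene)cyclohexane-1,2-diamine dianion, the enantiomer that hydrolyses the (S)-oxirane epimer; 0.55 equiv H2O) should leave the (R)-oxirane epimer tert-butyl{[(1S,2R)-2-(2,6-dimethoxy-4-{[(2R)-oxiran-2-yl]methyl}phenoxy)-1-(3,4,5-trimethoxyphenyl)propyl]oxy}dimethylsilane F2. Hydride opening at the terminal carbon (LiBHEt3, THF, 0 °C) should give (2S)-1-(3,5-dimethoxy-4-{[(1S,2R)-1-(tert-butyldimethylsilyloxy)-1-(3,4,5-trimethoxyphenyl)propan-2-yl]oxy}phenyl)propan-2-ol F3. Mitsunobu etherification of F3 with phenol 13 (PPh3, DIAD, THF) inverts the carbinol and comes back to the route at 16.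

Step 9 (methylenation, key step). The titanium reagent may deprotonate the doubly activated C7' methylene (titanium enolate, or loss of the phenoxide through a ketene) instead of adding to the carbonyl, and the terminal enol ether may hydrolyse or isomerise during isolation. If changing to Cp2TiMe2 does not help, the fallback dispenses with the titanium carbene, so the acetate can be installed early. It sets out from 8. Acetylation (Ac2O, pyridine, DMAP) should give (1S,2R)-2-(4-allyl-2,6-dimethoxyphenoxy)-1-(3,4,5-trimethoxyphenyl)propyl acetate F4. Wacker–Tsuji oxidation (PdCl2, CuCl, O2, DMF/H2O) should give (1S,2R)-2-[2,6-dimethoxy-4-(2-oxopropyl)phenoxy]-1-(3,4,5-trimethoxyphenyl)propyl acetate F5. Reduction with a Prelog-selective ketoreductase (NADPH, isopropanol recycling), or less selectively with the (R)-methyl oxazaborolidine and BH3·SMe2, should give (1S,2R)-2-{4-[(2S)-2-hydroxypropyl]-2,6-dimethoxyphenoxy}-1-(3,4,5-trimethoxyphenyl)propyl acetate F6. Mitsunobu etherification of F6 with (E)-2,6-dimethoxy-4-(prop-1-en-1-yl)phenol F7 (commercial, or from 1 by KOtBu/DMSO allyl-to-propenyl isomerisation) inverts C8' and comes back to the route at 20.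

Step 4 (chelation-controlled reduction). Zinc chelation by the weakly basic aryl ether oxygen may be too loose to control the face of hydride attack, and the α-aryloxy ketone may epimerise at C8 before it is reduced. The fallback reduces under non-chelating control and then inverts C7. It sets out from 7. LiBH(s-Bu)3 (THF, −78 °C) should give by Felkin–Anh attack the threo alcohol (1R,2R)-2-(4-allyl-2,6-dimethoxyphenoxy)-1-(3,4,5-trimethoxyphenyl)propan-1-ol F8. Mitsunobu esterification with 4-nitrobenzoic acid (PPh3, DIAD) should invert C7 to (1S,2R)-2-(4-allyl-2,6-dimethoxyphenoxy)-1-(3,4,5-trimethoxyphenyl)propyl 4-nitrobenzoate F9. Methanolysis (K2CO3, MeOH) comes back to the route at 8.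

**Further compounds**

F1 | step 10 | tert-butyl{[(1S,2R)-2-{2,6-dimethoxy-4-[(oxiran-2-yl)methyl]phenoxy}-1-(3,4,5-trimethoxyphenyl)propyl]oxy}dimethylsilane (both oxirane epimers) | C1OC1Cc1cc(OC)c(O[C@H](C)[C@@H](O[Si](C)(C)C(C)(C)C)c2cc(OC)c(OC)c(OC)c2)c(OC)c1
F2 | step 10 | tert-butyl{[(1S,2R)-2-(2,6-dimethoxy-4-{[(2R)-oxiran-2-yl]methyl}phenoxy)-1-(3,4,5-trimethoxyphenyl)propyl]oxy}dimethylsilane | C1O[C@@H]1Cc1cc(OC)c(O[C@H](C)[C@@H](O[Si](C)(C)C(C)(C)C)c2cc(OC)c(OC)c(OC)c2)c(OC)c1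
F3 | step 10 | (2S)-1-(3,5-dimethoxy-4-{[(1S,2R)-1-(tert-butyldimethylsilyloxy)-1-(3,4,5-trimethoxyphenyl)propan-2-yl]oxy}phenyl)propan-2-ol | C[C@H](O)Cc1cc(OC)c(O[C@H](C)[C@@H](O[Si](C)(C)C(C)(C)C)c2cc(OC)c(OC)c(OC)c2)c(OC)c1
F4 | step 9 | (1S,2R)-2-(4-allyl-2,6-dimethoxyphenoxy)-1-(3,4,5-trimethoxyphenyl)propyl acetate | C=CCc1cc(OC)c(O[C@H](C)[C@@H](OC(C)=O)c2cc(OC)c(OC)c(OC)c2)c(OC)c1
F5 | step 9 | (1S,2R)-2-[2,6-dimethoxy-4-(2-oxopropyl)phenoxy]-1-(3,4,5-trimethoxyphenyl)propyl acetate | CC(=O)Cc1cc(OC)c(O[C@H](C)[C@@H](OC(C)=O)c2cc(OC)c(OC)c(OC)c2)c(OC)c1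
F6 | step 9 | (1S,2R)-2-{4-[(2S)-2-hydroxypropyl]-2,6-dimethoxyphenoxy}-1-(3,4,5-trimethoxyphenyl)propyl acetate | C[C@H](O)Cc1cc(OC)c(O[C@H](C)[C@@H](OC(C)=O)c2cc(OC)c(OC)c(OC)c2)c(OC)c1
F7 | step 9 | (E)-2,6-dimethoxy-4-(prop-1-en-1-yl)phenol | C/C=C/c1cc(OC)c(O)c(OC)c1
F8 | step 4 | (1R,2R)-2-(4-allyl-2,6-dimethoxyphenoxy)-1-(3,4,5-trimethoxyphenyl)propan-1-ol | C=CCc1cc(OC)c(O[C@H](C)[C@H](O)c2cc(OC)c(OC)c(OC)c2)c(OC)c1
F9 | step 4 | (1S,2R)-2-(4-allyl-2,6-dimethoxyphenoxy)-1-(3,4,5-trimethoxyphenyl)propyl 4-nitrobenzoate | C=CCc1cc(OC)c(O[C@H](C)[C@@H](OC(=O)c2ccc(cc2)[N+](=O)[O-])c2cc(OC)c(OC)c(OC)c2)c(OC)c1
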